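Everything rests on opening the γ-lactone ring (O–C5–C6–C7–C8; side chain numbered C1 = OCH2, C2/C3 = epoxide, C4 = CH2) at C5–C6 and O–C8: C6, C7 with its methyl, and C8 amount to a masked methacrylate hung on carbinol C5. A single iridium-catalysed transfer-hydrogenative coupling oxidises the C5 primary alcohol, adds a 2-(ethoxycarbonyl)allyl unit under ligand control (C5 = S) and closes the α-methylene lactone by acyl transfer, so the base-labile β,γ-epoxy aldehyde is never handled. Its precursor is a (2R,3R)-epoxy alcohol, silylated at C1 and free at C5, made from but-3-yn-1-ol by carboalumination and Sharpless epoxidation; radical hydration of the methylene group, desilylation and Mitsunobu etherification complete the target.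

Key step: step 7

Remark on the target: the epoxide is 2R,3R (C1 and C4 trans), C5 is S and C7 is R, with the C7 hydroxyl trans to the C5 side chain on the lactone ring.

Assumption: the (S)-configured bisphosphine is taken to deliver the allyl unit to the Si face of aldehyde 11 (C5 = S). The sense is to be checked on the first sample of 13; if it is opposite, the antipodal ligand is used with nothing else changed.

Step 1
Reactants: 1 but-3-yn-1-ol
Product: 2 1-[(but-3-yn-1-yloxy)methyl]-4-methoxybenzene
Conditions: NaH, PMBCl, Bu4NI (cat.), THF/DMF, 0 °C to rt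
Reagents that add atoms: 4-methoxybenzyl chloride, COc1ccc(CCl)cc1
Why: Williamson etherification; the alkoxide of 1 forms selectively (the alkyne C–H is far less acidic) and displaces chloride from the benzylic halide under iodide catalysis.

Step 2
Reactants: 2 1-[(but-3-yn-1-yloxy)methyl]-4-methoxybenzene
Product: 5 (E)-5-[(4-methoxybenzyl)oxy]-3-methylpent-2-en-1-ol, via alkenyldimethylalane 3 (not isolated), via lithium alkenylalanate 4 (not isolated)
Conditions: AlMe3, Cp2ZrCl2 (cat.), CH2Cl2, 0 °C to rt; evaporate volatiles; n-BuLi, THF/hexane, −78 to 0 °C; (CH2O)n, rt; aq. Rochelle salt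
Reagents that add atoms: trimethylaluminium, C[Al](C)C; formaldehyde (as paraformaldehyde), C=O
Why: Negishi zirconium-catalysed carboalumination adds methyl and aluminium syn across the terminal alkyne with methyl on the internal carbon, and the derived alanate attacks formaldehyde with retention of geometry, which fixes the E olefin (CH2OH cis to methyl).

Step 3
Reactants: 5 (E)-5-[(4-methoxybenzyl)oxy]-3-methylpent-2-en-1-ol
Product: 6 [(2R,3R)-3-{2-[(4-methoxybenzyl)oxy]ethyl}-3-methyloxiran-2-yl]methanol
Conditions: Ti(Oi-Pr)4 (cat.), D-(−)-diethyl tartrate (cat.), t-BuOOH, 4 Å MS, CH2Cl2, −20 °C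
Reagents that add atoms: tert-butyl hydroperoxide, CC(C)(C)OO
Why: Sharpless asymmetric epoxidation of an E-trisubstituted allylic alcohol; the titanium D-tartrate complex sets both epoxide centres under reagent control as 2R,3R (the mirror image of the geraniol/L-tartrate outcome), and the PMB ether is inert.

Step 4
Reactants: 6 [(2R,3R)-3-{2-[(4-methoxybenzyl)oxy]ethyl}-3-methyloxiran-2-yl]methanol
Product: 7 tert-butyl{[(2R,3R)-3-{2-[(4-methoxybenzyl)oxy]ethyl}-3-methyloxiran-2-yl]methoxy}diphenylsilane
Conditions: TBDPSCl, imidazole, DMF, 0 °C to rt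
Reagents that add atoms: tert-butyl(chloro)diphenylsilane, CC(C)(C)[Si](Cl)(c1ccccc1)c1ccccc1
Why: Standard silylation of the only free hydroxyl; the bulky silyl ether should withstand DDQ, carbonate base at 70 °C and the radical hydration, and it blocks C1 from dehydrogenation in step 7.

Step 5
Reactants: 7 tert-butyl{[(2R,3R)-3-{2-[(4-methoxybenzyl)oxy]ethyl}-3-methyloxiran-2-yl]methoxy}diphenylsilane
Product: 8 2-[(2R,3R)-3-{[(tert-butyldiphenylsilyl)oxy]methyl}-2-methyloxiran-2-yl]ethan-1-ol
Conditions: DDQ, CH2Cl2/pH 7 buffer, 0 °C to rt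
Reagents that add atoms: none
Why: Oxidative PMB cleavage (hydride abstraction at the electron-rich benzylic carbon, then hydrolysis) under buffered neutral conditions that spare epoxide and silyl ether; opening of the epoxide by the freed C5 hydroxyl would need a 4-exo or 5-endo closure and is not expected.

Step 6
Reactants: 9 ethyl 2-(hydroxymethyl)acrylate
Product: 10 ethyl 2-{[(tert-butoxycarbonyl)oxy]methyl}acrylate
Conditions: Boc2O, DMAP (cat.), CH2Cl2, 0 °C to rt
Reagents that add atoms: di-tert-butyl dicarbonate, CC(C)(C)OC(=O)OC(=O)OC(C)(C)C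
Why: DMAP-catalysed O-acylation of the allylic alcohol gives the mixed carbonate, which ionises readily on iridium with loss of CO2 and tert-butoxide.

Step 7
Reactants: 8 2-[(2R,3R)-3-{[(tert-butyldiphenylsilyl)oxy]methyl}-2-methyloxiran-2-yl]ethan-1-ol; 10 ethyl 2-{[(tert-butoxycarbonyl)oxy]methyl}acrylate
Product: 13 (5S)-5-{[(2R,3R)-3-{[(tert-butyldiphenylsilyl)oxy]methyl}-2-methyloxiran-2-yl]methyl}-3-methylideneoxolan-2-one, via epoxy aldehyde 11 (not isolated), via hydroxy ester 12 (not isolated)
Conditions: [Ir(cod)Cl]2 (cat.), (S)-SEGPHOS-type bisphosphine (cat.), 4-cyano-3-nitrobenzoic acid (cat.), Cs2CO3 (cat.), 10 (2 equiv), THF, 60–70 °C, sealed vessel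
Reagents that add atoms: none
Why: The cyclometallated iridium C,O-benzoate takes up the C5 alkoxide of 8 and undergoes β-hydride elimination to aldehyde 11; the iridium hydride, after loss of HX, ionises carbonate 10 (CO2 and tert-butoxide leave) to a 2-(ethoxycarbonyl)allyl iridium species that adds through a closed chair-like transition state to form C5–C6. The closest known reaction type is the iridium-catalysed transfer-hydrogenative 2-(alkoxycarbonyl)allylation of primary alcohols to α-methylene-γ-butyrolactones, a variant of the Krische allylation. The lactone ring closes when the C5 alkoxide of 12 attacks the ester carbonyl (5-exo-trig acyl transfer, ethanol lost), forming O–C8. The new stereocentre C5 (S, Si-face addition) is set by the chiral bisphosphine on iridium and not by the remote epoxide, so the ligand antipode decides the epimer. The step needs oxidation at C5 only and survival of the β,γ-epoxy aldehyde: C1 is silylated, and 11 exists only in catalytic amounts beside the allyl donor in an aprotic medium with catalytic carbonate, so addition should outrun E1cB opening of the epoxide.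

Step 8
Reactants: 13 (5S)-5-{[(2R,3R)-3-{[(tert-butyldiphenylsilyl)oxy]methyl}-2-methyloxiran-2-yl]methyl}-3-methylideneoxolan-2-one
Product: 15 (3R,5S)-5-{[(2R,3R)-3-{[(tert-butyldiphenylsilyl)oxy]methyl}-2-methyloxiran-2-yl]methyl}-3-hydroxy-3-methyloxolan-2-one, via tertiary hydroperoxide 14 (not isolated)
Conditions: Mn(dpm)3 (cat.), PhSiH3, O2 (1 atm), i-PrOH/CH2Cl2, 0 °C; then P(OEt)3
Reagents that add atoms: dioxygen, O=O
Why: Mukaiyama-type hydrogen-atom-transfer hydration as known for α,β-unsaturated esters: Mn–H gives H to the terminal CH2 (which becomes the C7 methyl), the carbonyl-stabilised C7 radical should be trapped by O2 on the ring face anti to the C5 side chain (hydroxyl trans to it, 3R), and the phosphite reduces the hydroperoxide.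

Step 9
Reactants: 15 (3R,5S)-5-{[(2R,3R)-3-{[(tert-butyldiphenylsilyl)oxy]methyl}-2-methyloxiran-2-yl]methyl}-3-hydroxy-3-methyloxolan-2-one
Product: 16 (3R,5S)-3-hydroxy-5-{[(2R,3R)-3-(hydroxymethyl)-2-methyloxiran-2-yl]methyl}-3-methyloxolan-2-one
Conditions: TBAF, AcOH, THF, 0 °C to rt
Reagents that add atoms: none
Why: Fluoride-induced cleavage of the silyl ether; buffering with acetic acid keeps the medium from triggering Payne rearrangement of the freed 2,3-epoxy alcohol or opening of the lactone.

Step 10
Reactants: 16 (3R,5S)-3-hydroxy-5-{[(2R,3R)-3-(hydroxymethyl)-2-methyloxiran-2-yl]methyl}-3-methyloxolan-2-one; 17 7-hydroxy-8-methoxy-2H-chromen-2-one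
Product: 18 7-{[(2R,3R)-3-{[(2S,4R)-4-hydroxy-4-methyl-5-oxooxolan-2-yl]methyl}-3-methyloxiran-2-yl]methoxy}-8-methoxy-2H-chromen-2-one
Conditions: PPh3, DIAD, THF, 0 °C to rt
Reagents that add atoms: none
Why: Mitsunobu etherification; the acidic coumarin phenol displaces the oxyphosphonium of the primary C1 alcohol in an SN2 step that touches no stereocentre, and the tertiary C7 hydroxyl is too hindered to be activated.

Compound list
1 | but-3-yn-1-ol | C#CCCO | starting material
2 | 1-[(but-3-yn-1-yloxy)methyl]-4-methoxybenzene | C#CCCOCc1ccc(OC)cc1 | intermediate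
3 | (E)-{4-[(4-methoxybenzyl)oxy]-2-methylbut-1-en-1-yl}dimethylalane (not isolated) | C[Al](C)/C=C(\C)CCOCc1ccc(OC)cc1 | intermediate
4 | lithium butyl(dimethyl){(E)-4-[(4-methoxybenzyl)oxy]-2-methylbut-1-en-1-yl}alanate (not isolated) | [Li+].CCCC[Al-](C)(C)/C=C(\C)CCOCc1ccc(OC)cc1 | intermediate
5 | (E)-5-[(4-methoxybenzyl)oxy]-3-methylpent-2-en-1-ol | OC/C=C(\C)CCOCc1ccc(OC)cc1 | intermediate
6 | [(2R,3R)-3-{2-[(4-methoxybenzyl)oxy]ethyl}-3-methyloxiran-2-yl]methanol | OC[C@H]1O[C@]1(C)CCOCc1ccc(OC)cc1 | intermediate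
7 | tert-butyl{[(2R,3R)-3-{2-[(4-methoxybenzyl)oxy]ethyl}-3-methyloxiran-2-yl]methoxy}diphenylsilane | CC(C)(C)[Si](OC[C@H]1O[C@]1(C)CCOCc1ccc(OC)cc1)(c1ccccc1)c1ccccc1 | intermediate
8 | 2-[(2R,3R)-3-{[(tert-butyldiphenylsilyl)oxy]methyl}-2-methyloxiran-2-yl]ethan-1-ol | CC(C)(C)[Si](OC[C@H]1O[C@]1(C)CCO)(c1ccccc1)c1ccccc1 | intermediate
9 | ethyl 2-(hydroxymethyl)acrylate | C=C(CO)C(=O)OCC | starting material
10 | ethyl 2-{[(tert-butoxycarbonyl)oxy]methyl}acrylate | C=C(COC(=O)OC(C)(C)C)C(=O)OCC | intermediate
11 | 2-[(2R,3R)-3-{[(tert-butyldiphenylsilyl)oxy]methyl}-2-methyloxiran-2-yl]acetaldehyde (not isolated) | CC(C)(C)[Si](OC[C@H]1O[C@]1(C)CC=O)(c1ccccc1)c1ccccc1 | intermediate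
12 | ethyl (4S)-5-[(2R,3R)-3-{[(tert-butyldiphenylsilyl)oxy]methyl}-2-methyloxiran-2-yl]-4-hydroxy-2-methylidenepentanoate (not isolated) | CC(C)(C)[Si](OC[C@H]1O[C@]1(C)C[C@@H](O)CC(=C)C(=O)OCC)(c1ccccc1)c1ccccc1 | intermediate
13 | (5S)-5-{[(2R,3R)-3-{[(tert-butyldiphenylsilyl)oxy]methyl}-2-methyloxiran-2-yl]methyl}-3-methylideneoxolan-2-one | CC(C)(C)[Si](OC[C@H]1O[C@]1(C)C[C@@H]1CC(=C)C(=O)O1)(c1ccccc1)c1ccccc1 | intermediate
14 | (3R,5R)-5-{[(2R,3R)-3-{[(tert-butyldiphenylsilyl)oxy]methyl}-2-methyloxiran-2-yl]methyl}-3-hydroperoxy-3-methyloxolan-2-one (not isolated; same geometry as 15, the C5 descriptor changes by priority only) | CC(C)(C)[Si](OC[C@H]1O[C@]1(C)C[C@@H]1C[C@@](C)(OO)C(=O)O1)(c1ccccc1)c1ccccc1 | intermediate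
15 | (3R,5S)-5-{[(2R,3R)-3-{[(tert-butyldiphenylsilyl)oxy]methyl}-2-methyloxiran-2-yl]methyl}-3-hydroxy-3-methyloxolan-2-one | CC(C)(C)[Si](OC[C@H]1O[C@]1(C)C[C@@H]1C[C@@](C)(O)C(=O)O1)(c1ccccc1)c1ccccc1 | intermediate
16 | (3R,5S)-3-hydroxy-5-{[(2R,3R)-3-(hydroxymethyl)-2-methyloxiran-2-yl]methyl}-3-methyloxolan-2-one | OC[C@H]1O[C@]1(C)C[C@@H]1C[C@@](C)(O)C(=O)O1 | intermediate
17 | 7-hydroxy-8-methoxy-2H-chromen-2-one | COc1c(O)ccc2ccc(=O)oc12 | starting material
18 | 7-{[(2R,3R)-3-{[(2S,4R)-4-hydroxy-4-methyl-5-oxooxolan-2-yl]methyl}-3-methyloxiran-2-yl]methoxy}-8-methoxy-2H-chromen-2-one | COc1c(OC[C@H]2O[C@]2(C)C[C@@H]2C[C@@](C)(O)C(=O)O2)ccc2ccc(=O)oc12 | target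

Total step count: 10. Longest linear sequence: 9 steps (steps 1–5 and 7–10 from but-3-yn-1-ol; step 6 is a one-step side branch).

Steps most likely to fail

Step 7. The transient β,γ-epoxy aldehyde may be lost to base-induced opening of the epoxide faster than it is allylated, or the catalyst may give weak facial control on a mismatched substrate. The fallback separates oxidation from C–C bond formation and sets out from 8. Dess–Martin oxidation (NaHCO3, CH2Cl2, 0 °C) gives epoxy aldehyde 11, which is used at once without chromatography. It then enters a chromium-catalysed enantioselective Nozaki–Hiyama–Kishi-type 2-(alkoxycarbonyl)allylation with commercial ethyl 2-(bromomethyl)acrylate (CrCl2, chiral bis(oxazoline)-type ligand, Mn, Cp2ZrCl2, THF, rt) under neutral conditions. This gives hydroxy ester 12, which is lactonised on mild work-up and comes back to the route at 13. No compound outside the list is made (F0).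

Step 8. Oxygen trapping of the C7 radical may show poor facial selectivity, or plain reduction of the olefin may compete with hydration. The fallback sets out from 13 and replaces the radical step by enolate chemistry. Hydrogenation of the exocyclic olefin (H2, RhCl(PPh3)3, EtOAc) gives (5S)-5-{[(2R,3R)-3-{[(tert-butyldiphenylsilyl)oxy]methyl}-2-methyloxiran-2-yl]methyl}-3-methyloxolan-2-one F1 as a C3 epimer mixture, which does not matter. Enolisation (LiHMDS, THF, −78 °C) and hydroxylation with 3-phenyl-2-(phenylsulfonyl)oxaziridine follow. The oxidant should approach the enolate face anti to the C5 substituent, as is usual for γ-substituted butyrolactone enolates, and the sequence comes back to the route at 15.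

Step 10. The redox condensation may stall, or the betaine may attack the epoxy alcohol (epoxide opening or migration) before the phenol is coupled. The fallback sets out from 16 and uses a plain SN2 alkylation. Selective sulfonylation of the primary hydroxyl (TsCl, Et3N, DMAP cat., CH2Cl2, 0 °C) gives [(2R,3R)-3-{[(2S,4R)-4-hydroxy-4-methyl-5-oxooxolan-2-yl]methyl}-3-methyloxiran-2-yl]methyl 4-methylbenzenesulfonate F2. Displacement at C1 by the caesium phenoxide of 17 (Cs2CO3, DMF, rt) comes back to the route at 18. Direct attack at C1 is expected because the distal epoxide carbon is fully substituted, so C2 keeps its configuration.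

Further compounds
F0 | step 7 | none | none
F1 | step 8 | (5S)-5-{[(2R,3R)-3-{[(tert-butyldiphenylsilyl)oxy]methyl}-2-methyloxiran-2-yl]methyl}-3-methyloxolan-2-one (C3 epimers) | CC(C)(C)[Si](OC[C@H]1O[C@]1(C)C[C@@H]1CC(C)C(=O)O1)(c1ccccc1)c1ccccc1
F2 | step 10 | [(2R,3R)-3-{[(2S,4R)-4-hydroxy-4-methyl-5-oxooxolan-2-yl]methyl}-3-methyloxiran-2-yl]methyl 4-methylbenzenesulfonate | Cc1ccc(cc1)S(=O)(=O)OC[C@H]1O[C@]1(C)C[C@@H]1C[C@@](C)(O)C(=O)O1
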